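## Retrosynthetic overview
1. 9 ⇒ 7 + 6: cut the CH2–N bond. The nitrogen partner already carries its oxygen as an O-silyl ether, so the amine oxide is assembled by C–N bond formation and not by oxidising an amine.
2. 7 ⇒ 4: bromination of the C3-methyl C–H bond, run in the same flask as the C–N coupling.
3. 4 ⇒ 1: three ring C–Br bonds (C2, then C6, then C5) from one exhaustive electrophilic bromination.
4. 6 ⇒ 5: O-silylation of N,N-dimethylhydroxylamine.
5. Rings: none is built. The indole bicycle is bought intact in 1.

Assumption: the target has no stereocentre, because the ammonium nitrogen carries two identical methyl groups. It is achiral and needs no stereocontrol. 1,3-Dimethylindole and N,N-dimethylhydroxylamine hydrochloride are taken as catalogue chemicals.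

## Route

Step 1
Reactants: 1 1,3-dimethylindole
Product: 4 2,5,6-tribromo-1,3-dimethylindole, via 2-bromo-1,3-dimethylindole 2 (not isolated), via 2,6-dibromo-1,3-dimethylindole 3 (not isolated)
Conditions: NBS (3.1 equiv, three portions), dry DMF, 0 °C → rt, dark, 16 h; aq. Na2S2O3; recrystallise (EtOH)
Reagents that add atoms: N-bromosuccinimide (NBS), O=C1CCC(=O)N1Br
Why: Sequential electrophilic aromatic bromination (SEAr) takes the free enamine carbon C2 first, then C6 (para to the C3 enamine carbon) and then C5 (para to N), as expected for 2,3-disubstituted N-methylindoles, while C7 and C4 are shielded by the peri N-methyl and C3-methyl groups; no stereocentre is formed.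

Step 2
Reactants: 5 N,N-dimethylhydroxylamine hydrochloride
Product: 6 O-(tert-butyldimethylsilyl)-N,N-dimethylhydroxylamine
Conditions: TBSCl (1.05 equiv), imidazole (2.5 equiv), CH2Cl2, 0 °C → rt, 4 h; wash with H2O and cold pH 5 phosphate buffer; distil under reduced pressure
Reagents that add atoms: tert-butyldimethylsilyl chloride (TBSCl), CC(C)(C)[Si](C)(C)Cl
Why: This is a standard imidazole-mediated O-silylation (silyl ether formation) in which oxophilic silicon goes to the only O–H, and the weakly basic product stays in the organic layer while imidazole is washed out; no stereocentre is formed.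

Step 3
Reactants: 4 2,5,6-tribromo-1,3-dimethylindole; 6 O-(tert-butyldimethylsilyl)-N,N-dimethylhydroxylamine
Product: 9 2,5,6-tribromo-1-methylgramine N-oxide, via 2,5,6-tribromo-3-(bromomethyl)-1-methylindole 7 (not isolated), via silyloxyammonium bromide 8 (not isolated)
Conditions: NBS (1.05 equiv), AIBN (5 mol %), PhCF3, 85 °C, 1 h; cool to 0 °C, cannula-filter; 6 (1.5 equiv), MeCN, 0 °C → rt, 3 h; KF (3 equiv), MeOH, 0 °C, 30 min; basic alumina (CH2Cl2/MeOH), keep below 30 °C
Reagents that add atoms: 6 O-(tert-butyldimethylsilyl)-N,N-dimethylhydroxylamine, CN(C)O[Si](C)(C)C(C)(C)C (gives the Me2N–O unit); N-bromosuccinimide, O=C1CCC(=O)N1Br (its Br stands only in 7 and 8)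
Why: Proposed new method: one-flask conversion of a heterobenzylic C–H bond into a tertiary amine N-oxide, using an O-silyl-N,N-dialkylhydroxylamine as a masked amine-oxide nucleophile – (i) Wohl–Ziegler bromination takes the weakest C–H (C3–CH3; the ring is shut down by three Br, and an ionic path through the 3-bromoindoleninium ion and loss of HBr ends at the same 7); (ii) 7 ionises easily in MeCN to the 2-bromo-3-methyleneindoleninium ion and is captured by 6 in a Menshutkin-type N-alkylation, where the silyl cap leaves N as the only nucleophilic site, needs neither base nor water (no succinimide N-alkylation, no hydrolysis of 7) and keeps the product O-blocked as 8 so that remaining 7 cannot O-alkylate it; (iii) fluoride then cleaves the activated Si–O bond (amine oxide as leaving group, strong Si–F bond) at 0 °C, faster than it acts as a base (no Polonovski-type elimination) and well below the temperature of Meisenheimer rearrangement; the closest known reaction types are N-alkylation of free N,N-dialkylhydroxylamines by benzyl halides to amine-oxide hydrohalides and amine displacement on gramine-type electrophiles; no stereocentre is formed.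

## Compound list
1 | 1,3-dimethylindole | Cc1cn(C)c2ccccc12 | starting material
2 | 2-bromo-1,3-dimethylindole | Cc1c(Br)n(C)c2ccccc12 | intermediate
3 | 2,6-dibromo-1,3-dimethylindole | Cc1c(Br)n(C)c2cc(Br)ccc12 | intermediate
4 | 2,5,6-tribromo-1,3-dimethylindole | Cc1c(Br)n(C)c2cc(Br)c(Br)cc12 | intermediate
5 | N,N-dimethylhydroxylamine hydrochloride | CN(C)O.Cl | starting material
6 | O-(tert-butyldimethylsilyl)-N,N-dimethylhydroxylamine | CN(C)O[Si](C)(C)C(C)(C)C | intermediate
7 | 2,5,6-tribromo-3-(bromomethyl)-1-methylindole | Cn1c(Br)c(CBr)c2cc(Br)c(Br)cc21 | intermediate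
8 | N-(tert-butyldimethylsilyloxy)-N,N-dimethyl-1-(2,5,6-tribromo-1-methylindol-3-yl)methanaminium bromide | Cn1c(Br)c(C[N+](C)(C)O[Si](C)(C)C(C)(C)C)c2cc(Br)c(Br)cc21.[Br-] | intermediate
9 | 2,5,6-tribromo-1-methylgramine N-oxide (N,N-dimethyl-1-(2,5,6-tribromo-1-methyl-1H-indol-3-yl)methanamine N-oxide; achiral) | Cn1c(Br)c(C[N+](C)(C)[O-])c2cc(Br)c(Br)cc21 | target

## Step count and risks
Total step count: 3. Longest linear sequence: 2 (1 → 4 → 9).

**Step 3 (the new step).**
- Risks: bromination may occur at N–CH3 or twice at C3–CH3. Quaternisation of the weakly basic 6 may be slow or reversible. 8 may be lost by solvolysis or Polonovski-type elimination before it is unmasked.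
- Fallback (known chemistry only): it sets out from 7, generated from 4 as in step 3, and comes back at 9. The filtered PhCF3 solution of 7 is run into Me2NH (2 M in THF, 4 equiv) at 0 °C. This ordinary amine alkylation gives 2,5,6-tribromo-1-methylgramine F1, which is purified by acid–base extraction. mCPBA (1.05 equiv, CH2Cl2, 0 °C) then oxidises the aliphatic tertiary amine to 9; the tribrominated indole π-system is too electron-poor to compete. The N–O bond is thus made last by amine oxidation instead of arriving on the nucleophile.

**Step 1.**
- Risks: 4- or 7-bromo regioisomers may form. The side chain may be brominated through the 3-bromoindoleninium ion. Traces of water may divert material to the oxindole.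
- Fallback: it sets out from 1 and comes back at 4. DDQ (2.1 equiv, THF/H2O 9:1, 0 °C → rt) oxidises the C3-methyl group to 1-methylindole-3-carbaldehyde F2. The formyl group deactivates the pyrrole ring, so Br2 (2.2 equiv, AcOH, rt) should enter only at C5 and C6, as 3-carbonylindoles do, to give 5,6-dibromo-1-methylindole-3-carbaldehyde F3. Ionic deoxygenation (Et3SiH 2.5 equiv, TFA, CH2Cl2, 0 °C) restores the methyl group in 5,6-dibromo-1,3-dimethylindole F4. One equivalent of NBS (CH2Cl2, 0 °C) then brominates the only free pyrrole carbon, C2, to give 4.

**Step 2.**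
- Risks: 6 may be lost through volatility or hydrolysis. It may also carry traces of imidazole, which would quaternise 7.
- Fallback: it sets out from 5 and comes back at 9, leaving out 6 and 8. 5 (3 equiv) is stirred with NaHCO3 (6 equiv) in MeCN to free N,N-dimethylhydroxylamine F5, and the filtered solution of 7 is added at 0 °C. Neutral dialkylhydroxylamines alkylate on nitrogen, which gives N-hydroxy-N,N-dimethyl-1-(2,5,6-tribromo-1-methylindol-3-yl)methanaminium bromide F6. The same bicarbonate deprotonates F6 to 9. Bicarbonate is too weak to deprotonate any residual succinimide, and the excess of F5 outcompetes O-alkylation of 9 by 7.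

## Further compounds
F1 | step 3 | 2,5,6-tribromo-1-methylgramine | CN(C)Cc1c(Br)n(C)c2cc(Br)c(Br)cc12
F2 | step 1 | 1-methylindole-3-carbaldehyde | Cn1cc(C=O)c2ccccc21
F3 | step 1 | 5,6-dibromo-1-methylindole-3-carbaldehyde | Cn1cc(C=O)c2cc(Br)c(Br)cc21
F4 | step 1 | 5,6-dibromo-1,3-dimethylindole | Cc1cn(C)c2cc(Br)c(Br)cc12
F5 | step 2 | N,N-dimethylhydroxylamine (free base) | CN(C)O
F6 | step 2 | N-hydroxy-N,N-dimethyl-1-(2,5,6-tribromo-1-methylindol-3-yl)methanaminium bromide | Cn1c(Br)c(C[N+](C)(C)O)c2cc(Br)c(Br)cc21.[Br-]
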